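Chains grow slowly: in the spring run free monomer takes from 3.00 min to 15.0 min to fall from 79% to 39%. Yet each molecule of free monomer meets a fork before that slow stretch, and the runs show it. The sum of free monomer and monomer in chains lacks 14.0% in spring at 6.00 min and 29.0% in autumn at 2.00 min, readings close to the charged ratios c(protic impurity)/c(free monomer), 13.7% and 30.0%.

the same everywhere: free monomer 0.80 M; initiator 70 mM
- spring: transfer agent 8 mM; protic impurity 0.11 M; run made earlier
- autumn: transfer agent 8 mM; protic impurity 0.24 M; run made earlier
- flask: transfer agent 8.00 mM; protic impurity 0.160 M; time 12 min

- spring (time / min: monomer in chains / %, free monomer / %): 3.00: 9, 79; 6.00: 20, 66; 8.00: 25, 61; 12.0: 38, 48; 15.0: 42, 39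
- autumn (time / min: monomer in chains / %, free monomer / %): 1.00: 1, 65; 2.00: 7, 64; 4.00: 9, 60; 8.00: 22, 49; 15.0: 36, 33

(readings scatter by 1.5 percentage points)

* average number of monomer units in a chain (chains begun, living or dead) at 12 min
* part of the free monomer that has reacted at 12 min

- the average divides the monomer in chains by the number of chains begun, living and dead together
- the numbers in the tables scatter by 1.5 percentage points (one standard deviation)
- steps that have been proposed: living end + transfer agent -> dead chain; initiator + monomer in chains -> spent initiator; protic impurity + free monomer -> quenched substrate; free monomer + living end -> monomer in chains + living end; free monomer + initiator -> living end + monomer in chains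
- the earlier runs do not show the number of chains; that part of a forecast is a guess

So each protic impurity, the limiting reagent of this quench, appears to take one free monomer. For the flask this gives 20.0%: the tithe, the part of the charged free monomer lost to the impurity at the first fork.

At the second fork, the survivors still free at 15.0 min read 45.2% in spring and 47.1% in autumn, much alike despite different impurity. Initiator and transfer agent stand in the flask as in both runs, so they need no value of their own. The spring reading at 12.0 min gives a survival of 55.7%, and its scatter passes to the flask scaled by 0.928. Going from the spring impurity to the flask's moves the tithe by 6.2 percentage points and c by 3.5 points, so the impurity charge matters.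

My reckoning for the flask gives c = 55.5%. Scaling the spring chains and dividing by the whole initiator charge gives dp near 4.03, a guess, since no run shows the number of chains. The forecast says dp 4.1 (3.6 to 5.5) and c 54% (51% to 57%), lower than my c, holding that “the impurity quickly destroys one monomer each”.

    living end + transfer agent → dead chain (kL = 5.60 M⁻¹ min⁻¹)
    initiator + monomer in chains → spent initiator (k = 0.180 M⁻¹ min⁻¹)
    protic impurity + free monomer → quenched substrate (k = 10.0 M⁻¹ min⁻¹)
    free monomer + living end → monomer in chains + living end, rate k4*[living end]*[free monomer] (k = 0.910 M⁻¹ min⁻¹)
    free monomer + initiator → living end + monomer in chains (k = 0.410 M⁻¹ min⁻¹)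

The flask gives dp 4.40 and c 54.4%. Its quenched substrate stands at 20.0% at 12.0 min, equal to the tithe, with protic impurity at 0% of its charge. In a neighbouring flask, the same but with 0.48 M of free monomer, the tithe is 33.3%, and its quenched substrate reads 33.3% at 12.0 min, so 66.7% of its charge remains, held as free monomer, 40.6%, monomer in chains, 25.2%, and spent initiator, 0.794%.

The data are calculated on assumed constants, noise included.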